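**Retrosynthetic overview**
- The target is a 2-methoxy-6-alkyl-1,4-benzoquinone. The six-membered quinone ring is opened back to a 3-hydroxy-5-methoxyphenyl ring, whose free para carbon (between OMe and the side chain) is oxidised last with Fremy's salt.
- The strategy rests on the two-carbon unit between ring and chain: the ring-bound CH2 and the adjacent acetoxy-bearing CH (C1 and C2 of the tridecyl chain). This is a vinyl group with a heteroatom (B, later O) on its inner carbon.
- Both flanking C–C bonds (aryl–CH2 and CH–undecyl) and the (R)-stereocentre are made at once by a three-component conjunctive coupling of undecyl pinacol boronate, vinyllithium and an aryl triflate.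
- The pieces come from 1-undecene (hydroboration), 5-methoxyresorcinol (monobenzylation, triflation) and tetravinyltin (Sn–Li exchange).
- No ring is formed: the benzene ring is bought and becomes the quinone in the final step.

Key step: step 5

Assumption: the (Rp,Rp) hand of the MandyPhos ligand is taken as the one that gives the (R)-boronate when a primary alkyl group migrates; this is to be checked on alcohol 10 (Mosher esters) in the first run, and the (Sp,Sp) antipode is used with no other change if the sense is reversed.

**Route**

Step 1
Reactants: 1 1-undecene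
Product: 2 undecylboronic acid pinacol ester (2-undecyl-4,4,5,5-tetramethyl-1,3,2-dioxaborolane)
Conditions: HBpin (1.2 equiv), [Ir(cod)Cl]2 (1.5 mol%), dppm (3 mol%), CH2Cl2, rt
Reagents that add atoms: pinacolborane, CC1(C)OBOC1(C)C
Why: Iridium-catalysed hydroboration of a terminal alkene with pinacolborane places boron on the terminal carbon (anti-Markovnikov) and gives the primary alkyl boronate without chain isomerisation.

Step 2
Reactants: 3 5-methoxyresorcinol
Product: 4 3-(benzyloxy)-5-methoxyphenol
Conditions: BnBr (0.6 equiv), K2CO3 (0.7 equiv), DMF, rt; unreacted 3 recovered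
Reagents that add atoms: benzyl bromide, BrCc1ccccc1
Why: Williamson ether synthesis on one of two equivalent phenols; keeping the diol in excess over benzyl bromide should bias the statistical mixture toward the mono-ether, which is separated from recovered diol and bis-ether by chromatography.

Step 3
Reactants: 4 3-(benzyloxy)-5-methoxyphenol
Product: 5 3-(benzyloxy)-5-methoxyphenyl trifluoromethanesulfonate
Conditions: Tf2O (1.2 equiv), pyridine (2.5 equiv), CH2Cl2, 0 °C
Reagents that add atoms: trifluoromethanesulfonic anhydride, O=S(=O)(OS(=O)(=O)C(F)(F)F)C(F)(F)F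
Why: Standard O-sulfonylation of a phenol with triflic anhydride and pyridine gives the aryl triflate, a halide-free electrophile for the coupling.

Step 4
Reactants: 6 tetravinyltin
Product: 7 vinyllithium (halide-free, used as a titrated Et2O solution)
Conditions: n-BuLi (hexanes), pentane, rt, Ar; precipitate filtered, washed with pentane, dissolved in Et2O, titrated
Reagents that add atoms: n-butyllithium, [Li]CCCC
Why: Tin–lithium exchange of tetravinyltin with n-butyllithium should precipitate halide-free vinyllithium from pentane while the butylstannane stays in solution.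

Step 5
Reactants: 2 undecylboronic acid pinacol ester; 7 vinyllithium; 5 3-(benzyloxy)-5-methoxyphenyl trifluoromethanesulfonate
Product: 9 (R)-2-[1-(3-(benzyloxy)-5-methoxyphenyl)tridecan-2-yl]-4,4,5,5-tetramethyl-1,3,2-dioxaborolane, via lithium undecyl(vinyl)pinacolatoborate 8 (not isolated)
Conditions: 2 + 7 (1.0 equiv), Et2O, 0 °C → rt; solvent exchange to THF; Pd(OAc)2 (2 mol%), (Rp,Rp)-MandyPhos (2.4 mol%), 5 (1.1 equiv), THF, 60 °C
Reagents that add atoms: none
Why: Pd(0)/MandyPhos adds oxidatively to triflate 5 to give a cationic arylpalladium(II) species that binds the vinyl group of ate complex 8; this triggers an anti 1,2-shift of the undecyl group from boron to the boron-bearing carbon as palladium bonds to the terminal carbon, and reductive elimination of the β-boryl alkylpalladium then forms the aryl–CH2 bond. The closest known reaction type is the palladium-catalysed enantioselective conjunctive cross-coupling of vinylboron ate complexes with aryl triflates, whose scope covers primary alkyl migrating groups and unhindered, electron-rich aryl triflates. No ring is closed; the two skeletal bonds aryl–CH2 and CH–undecyl are formed in one operation. The single new stereocentre (C2 of the tridecyl chain, R) is set by the chiral ferrocenyl bisphosphine, which selects the enantioface of the palladium-bound vinyl group during the metallate shift. The step needs the conjunctive pathway to outrun direct Suzuki transfer of vinyl or undecyl and β-hydride elimination; the non-coordinating triflate counter-ion, the halide-free vinyllithium and the chelating wide-bite-angle ligand (no open cis site) should secure this.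

Step 6
Reactants: 9 (R)-pinacol boronate
Product: 10 (R)-1-[3-(benzyloxy)-5-methoxyphenyl]tridecan-2-ol
Conditions: 30% H2O2, 3 M aq. NaOH, THF, 0 °C → rt; Na2S2O3 quench
Reagents that add atoms: hydrogen peroxide, OO
Why: Alkaline peroxide oxidation of the C–B bond proceeds by 1,2-migration of carbon from boron to oxygen with retention, so the (R)-boronate should give the (R)-alcohol; the aryl ethers are inert.

Step 7
Reactants: 10 (R)-1-[3-(benzyloxy)-5-methoxyphenyl]tridecan-2-ol
Product: 11 (R)-1-[3-(benzyloxy)-5-methoxyphenyl]tridecan-2-yl acetate
Conditions: Ac2O (1.5 equiv), pyridine, DMAP (cat.), CH2Cl2, rt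
Reagents that add atoms: acetic anhydride, CC(=O)OC(C)=O
Why: DMAP-catalysed acylation of the secondary alcohol occurs at oxygen only and leaves the stereocentre untouched.

Step 8
Reactants: 11 (R)-1-[3-(benzyloxy)-5-methoxyphenyl]tridecan-2-yl acetate
Product: 12 (R)-1-(3-hydroxy-5-methoxyphenyl)tridecan-2-yl acetate
Conditions: H2 (1 atm), 10% Pd/C, EtOAc, rt
Reagents that add atoms: none
Why: Catalytic hydrogenolysis cleaves the aryl benzyl ether; the acetate is homobenzylic (not benzylic) and, like the methyl ether, should be inert under 1 atm of hydrogen.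

Step 9
Reactants: 12 (R)-1-(3-hydroxy-5-methoxyphenyl)tridecan-2-yl acetate
Product: 13 (R)-1-(5-methoxy-3,6-dioxocyclohexa-1,4-dien-1-yl)tridecan-2-yl acetate (target, CNP0137521.1)
Conditions: Fremy's salt (2.5 equiv), aq. KH2PO4 (pH ≈ 6), acetone/H2O, 0 °C → rt; neutral work-up
Reagents that add atoms: potassium nitrosodisulfonate (Fremy's salt), [K+].[K+].[O]N(S(=O)(=O)[O-])S(=O)(=O)[O-]
Why: Teuber oxidation: Fremy's radical abstracts the phenolic hydrogen and a second equivalent adds at the free para carbon (between OMe and the side chain), giving the 2-methoxy-6-alkyl-1,4-benzoquinone under near-neutral conditions that spare the acetate and avoid base-induced loss of acetic acid from the product.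

**Compound list**
1 | 1-undecene | C=CCCCCCCCCC | starting material
2 | undecylboronic acid pinacol ester | CCCCCCCCCCCB1OC(C)(C)C(C)(C)O1 | intermediate
3 | 5-methoxyresorcinol | COc1cc(O)cc(O)c1 | starting material
4 | 3-(benzyloxy)-5-methoxyphenol | COc1cc(O)cc(OCc2ccccc2)c1 | intermediate
5 | 3-(benzyloxy)-5-methoxyphenyl trifluoromethanesulfonate | COc1cc(OCc2ccccc2)cc(OS(=O)(=O)C(F)(F)F)c1 | intermediate
6 | tetravinyltin | C=C[Sn](C=C)(C=C)C=C | starting material
7 | vinyllithium | [Li]C=C | intermediate
8 | lithium undecyl(vinyl)pinacolatoborate (ate complex, not isolated) | [Li+].CCCCCCCCCCC[B-]1(C=C)OC(C)(C)C(C)(C)O1 | intermediate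
9 | (R)-2-[1-(3-(benzyloxy)-5-methoxyphenyl)tridecan-2-yl]-4,4,5,5-tetramethyl-1,3,2-dioxaborolane | CCCCCCCCCCC[C@H](Cc1cc(OC)cc(OCc2ccccc2)c1)B1OC(C)(C)C(C)(C)O1 | intermediate
10 | (R)-1-[3-(benzyloxy)-5-methoxyphenyl]tridecan-2-ol | CCCCCCCCCCC[C@H](Cc1cc(OC)cc(OCc2ccccc2)c1)O | intermediate
11 | (R)-1-[3-(benzyloxy)-5-methoxyphenyl]tridecan-2-yl acetate | CCCCCCCCCCC[C@H](Cc1cc(OC)cc(OCc2ccccc2)c1)OC(C)=O | intermediate
12 | (R)-1-(3-hydroxy-5-methoxyphenyl)tridecan-2-yl acetate | CCCCCCCCCCC[C@H](Cc1cc(O)cc(OC)c1)OC(C)=O | intermediate
13 | (R)-1-(5-methoxy-3,6-dioxocyclohexa-1,4-dien-1-yl)tridecan-2-yl acetate | CCCCCCCCCCC[C@H](CC1=CC(=O)C=C(OC)C1=O)OC(C)=O | target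

**Totals**
Total step count: 9. Longest linear sequence: 7 steps (3 → 4 → 5 → 9 → 10 → 11 → 12 → 13; steps 2, 3, 5, 6, 7, 8, 9).

**Steps most likely to fail**

1. Step 5 (conjunctive coupling). Direct Suzuki transfer of the vinyl or undecyl group may outcompete the metallate shift, and enantioface discrimination may erode with the long, flexible migrating group. The fallback sets out from triflate 5 and returns at boronate 9. Commercial 1-tridecyne is hydroborated with pinacolborane (Cp2ZrHCl cat.) to (E)-tridec-1-enyl pinacol boronate F1. Suzuki–Miyaura coupling of F1 with 5 (Pd(dppf)Cl2, K3PO4, dioxane/H2O, 80 °C) gives (E)-1-(benzyloxy)-3-methoxy-5-(tridec-1-en-1-yl)benzene F2. Copper-catalysed enantioselective protoboration of F2 (CuCl, NaOt-Bu, chiral NHC or bisphosphine ligand, B2pin2, MeOH, THF) adds copper at the benzylic carbon and boron at the alkyl-bearing carbon, and protonation should deliver 9. The stereocentre is then set by the copper ligand instead of by palladium.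

2. Step 9 (Fremy's salt oxidation). Oxidation at an ortho carbon, radical dimerisation, or poor contact of the lipophilic phenol with the aqueous oxidant may lower the yield, and any basic excursion may eliminate acetic acid from the product. The fallback sets out from phenol 12 and returns at target 13. Two-electron oxidation with PhI(OAc)2 (2.2 equiv) in MeOH at 0 °C should give the p-quinone monoketal (R)-1-(5,6,6-trimethoxy-3-oxocyclohexa-1,4-dien-1-yl)tridecan-2-yl acetate F6. Mild aqueous acid (dilute HCl/THF, rt) then hydrolyses the ketal of F6 to 13, so the para oxygen is introduced by an ionic instead of a radical pathway.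

3. Step 4 (halide-free vinyllithium). Incomplete tin–lithium exchange or carry-over of n-butyllithium and stannanes would give a titre that misleads and a competing butyl ate complex, which scrambles the migrating group in step 5. The fallback sets out from triflate 5 and returns at alcohol 10, with no vinyllithium or tin. Undecylmagnesium bromide F3 (from 1-bromoundecane and Mg, THF) is added to commercial vinylboronic acid neopentyl glycol ester to give bromomagnesium undecyl(vinyl)(neopentylglycolato)borate F4. With NaOTf as halide scavenger in THF/DMSO, Pd(OAc)2/MandyPhos and 5, the same conjunctive coupling should give (R)-2-[1-(3-(benzyloxy)-5-methoxyphenyl)tridecan-2-yl]-5,5-dimethyl-1,3,2-dioxaborinane F5. Oxidation of F5 with NaOH/H2O2 gives 10.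

**Further compounds**
F1 | step 5 | (E)-tridec-1-enyl pinacol boronate | CCCCCCCCCCC/C=C/B1OC(C)(C)C(C)(C)O1
F2 | step 5 | (E)-1-(benzyloxy)-3-methoxy-5-(tridec-1-en-1-yl)benzene | CCCCCCCCCCC/C=C/c1cc(OC)cc(OCc2ccccc2)c1
F3 | step 4 | undecylmagnesium bromide | CCCCCCCCCCC[Mg]Br
F4 | step 4 | bromomagnesium undecyl(vinyl)(neopentylglycolato)borate | CCCCCCCCCCC[B-]1(C=C)OCC(C)(C)CO1.[Mg+2].[Br-]
F5 | step 4 | (R)-2-[1-(3-(benzyloxy)-5-methoxyphenyl)tridecan-2-yl]-5,5-dimethyl-1,3,2-dioxaborinane | CCCCCCCCCCC[C@H](Cc1cc(OC)cc(OCc2ccccc2)c1)B1OCC(C)(C)CO1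
F6 | step 9 | (R)-1-(5,6,6-trimethoxy-3-oxocyclohexa-1,4-dien-1-yl)tridecan-2-yl acetate | CCCCCCCCCCC[C@H](CC1=CC(=O)C=C(OC)C1(OC)OC)OC(C)=O
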